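**Strategy.** The upper 1,3-diarylpropan-2-ol unit is read as a gallocatechin whose pyran ring has been opened. Its diarylmethine carbon is C2 of a flavan, its phloroglucinol ring is the former ring A, and the bond from that carbon to C8 of the lower gallocatechin stands where the O1–C2 bond was. Both halves therefore come from the two commercial enantiomers of gallocatechin. In the key step 6,8-dibromo-(+)-gallocatechin opens at O1–C2 to a ring B para-quinone methide, which C8 of penta-O-benzyl-(−)-gallocatechin captures in a Friedel–Crafts 1,6-addition. This forms the C–C bond, unveils the phloroglucinol ring and sets the diarylmethine stereocentre. Double galloylation and hydrogenolysis finish the route.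

Key step: step 3

Remark on the chemistry: (+)-gallocatechin (2R,3S) and (−)-gallocatechin (2S,3R) are both taken as purchasable single enantiomers. The lower unit of the target has the (2S,3R) configuration of (−)-gallocatechin; the upper carbinol carbon has the 3S configuration of (+)-gallocatechin.

**Step 1**
Reactants: 1 (−)-gallocatechin
Product: 2 penta-O-benzyl-(−)-gallocatechin [(2S,3R)-5,7-bis(benzyloxy)-2-[3,4,5-tris(benzyloxy)phenyl]chroman-3-ol]
Conditions: BnBr (5.5 equiv), K2CO3, DMF, 0 °C to rt, argon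
Reagents that add atoms: benzyl bromide, BrCc1ccccc1
Why: Williamson ether synthesis on the five phenols should leave the aliphatic 3-OH free and cap the 4'-phenoxide before base-induced C2 epimerisation can set in, so both stereocentres are kept.

**Step 2**
Reactants: 3 (+)-gallocatechin
Product: 4 6,8-dibromo-(+)-gallocatechin [(2R,3S)-6,8-dibromo-2-(3,4,5-trihydroxyphenyl)chromane-3,5,7-triol]
Conditions: NBS (2.05 equiv), THF, −40 °C to 0 °C, dark, argon
Reagents that add atoms: N-bromosuccinimide, O=C1CCC(=O)N1Br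
Why: Electrophilic aromatic bromination should take place at C6 and C8 of the phloroglucinol-type ring A, by far the most nucleophilic carbons (the known ring A halogenation of free flavan-3-ols), and leave ring B and the stereocentres untouched.

**Step 3**
Reactants: 4 dibromo-(+)-gallocatechin; 2 penta-O-benzyl-(−)-gallocatechin
Product: 6 (2S,3R)-5,7-bis(benzyloxy)-8-[(1R,2S)-3-(3,5-dibromo-2,4,6-trihydroxyphenyl)-2-hydroxy-1-(3,4,5-trihydroxyphenyl)propyl]-2-[3,4,5-tris(benzyloxy)phenyl]chroman-3-ol, via para-quinone methide 5 (not isolated)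
Conditions: (PhO)2P(O)OH (20 mol %), HFIP–CH2Cl2 (1:4), 25–40 °C, argon; the dibromide is added slowly to the benzylated nucleophile, which is kept in twofold excess and recovered on chromatography
Reagents that add atoms: none
Why: Phosphoric acid catalysis shuttles the proton of the free 4'-OH of the dibromide to O1 and opens the O1–C2 bond of ring C (the ring–chain tautomerism by which flavan-3-ols epimerise at C2) to the neutral para-quinone methide, whose exocyclic carbon (the former C2) is attacked in its O-protonated form by C8 of the benzylated nucleophile in a Friedel–Crafts 1,6-addition that rearomatises ring B, so the step is a pure addition in which every atom of both partners ends up in the product. The closest known reactions are the acid-catalysed phenolation of flavan-3-ols, which opens the pyran ring and arylates C2, and the Brønsted-acid-catalysed 1,6-arylation of para-quinone methides by electron-rich arenes. No ring is closed: ring C of the dibromide is opened, and re-closure by the ring A phenol or addition of HFIP or of a hydroxyl is reversible and only returns material to the quinone methide. The new (1R) stereocentre is set by the neighbouring (2S) carbinol carbon: in the quinone methide its C–H eclipses the quinone methide ring (1,3-allylic strain; the symmetric ring B leaves no E/Z isomers), and the arene should enter anti to the bulky (3,5-dibromo-2,4,6-trihydroxyphenyl)methyl group, on the face of the small hydroxyl. Chemoselectivity rests on the fact that only the dibromide has a free para-hydroxyl and an electron-poor aryloxide leaving group, so that the perbenzylated partner cannot open to a quinone methide and acts only as nucleophile, while the bromines at C6 and C8 keep ring A of the dibromide and of the product from acting as a competing nucleophile. Regioselectivity for C8 of the nucleophile over C6, which lies between two benzyloxy groups, follows the behaviour of benzylated flavan-3-ols as nucleophiles in interflavan bond formation.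

**Step 4**
Reactants: 6 coupling product with six free phenols
Product: 7 (2S,3R)-5,7-bis(benzyloxy)-8-{(1R,2S)-3-[2,4,6-tris(benzyloxy)-3,5-dibromophenyl]-2-hydroxy-1-[3,4,5-tris(benzyloxy)phenyl]propyl}-2-[3,4,5-tris(benzyloxy)phenyl]chroman-3-ol
Conditions: BnBr (8 equiv), K2CO3, DMF, rt to 40 °C, argon
Reagents that add atoms: benzyl bromide, BrCc1ccccc1
Why: Williamson ether synthesis should alkylate only the six phenols (those flanked by bromine are the most acidic) and leave the two secondary alcohols free for esterification, with no stereocentre involved.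

**Step 5**
Reactants: 7 diol; 8 3,4,5-tris(benzyloxy)benzoic acid (3 equiv)
Product: 9 (2S,3R)-5,7-bis(benzyloxy)-8-{(1R,2S)-3-[2,4,6-tris(benzyloxy)-3,5-dibromophenyl]-2-[3,4,5-tris(benzyloxy)benzoyloxy]-1-[3,4,5-tris(benzyloxy)phenyl]propyl}-2-[3,4,5-tris(benzyloxy)phenyl]chroman-3-yl 3,4,5-tris(benzyloxy)benzoate
Conditions: DCC (3.2 equiv), DMAP (0.5 equiv), CH2Cl2, rt to 40 °C
Reagents that add atoms: none
Why: Steglich esterification, the usual way to galloylate benzylated flavan-3-ols, should acylate both secondary alcohols at oxygen with retention at both carbinol carbons.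

**Step 6**
Reactants: 9 perbenzylated dibromo bis-gallate
Product: 10 target, (2S,3R)-5,7-dihydroxy-8-[(1R,2S)-2-(3,4,5-trihydroxybenzoyloxy)-1-(3,4,5-trihydroxyphenyl)-3-(2,4,6-trihydroxyphenyl)propyl]-2-(3,4,5-trihydroxyphenyl)chroman-3-yl 3,4,5-trihydroxybenzoate
Conditions: H2 (1 atm), Pd(OH)2 on carbon, Et3N (2.2 equiv), THF–MeOH (1:1), rt
Reagents that add atoms: none
Why: Catalytic hydrogenolysis should cleave all seventeen benzyl ethers and, with Et3N as HBr scavenger, both aryl C–Br bonds in one operation (the known end-game for bromine-blocked benzylated proanthocyanidins), leaving the gallate esters, the flavan ring and all four stereocentres intact.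

**Compound list**

1 | (−)-gallocatechin, (2S,3R)-2-(3,4,5-trihydroxyphenyl)chromane-3,5,7-triol | Oc1cc(O)c2c(c1)O[C@@H](c1cc(O)c(O)c(O)c1)[C@H](O)C2 | starting material
2 | penta-O-benzyl-(−)-gallocatechin, (2S,3R)-5,7-bis(benzyloxy)-2-[3,4,5-tris(benzyloxy)phenyl]chroman-3-ol | C(c1ccccc1)Oc1cc(OCc3ccccc3)c2c(c1)O[C@@H](c1cc(OCc3ccccc3)c(OCc3ccccc3)c(OCc3ccccc3)c1)[C@H](O)C2 | intermediate
3 | (+)-gallocatechin, (2R,3S)-2-(3,4,5-trihydroxyphenyl)chromane-3,5,7-triol | Oc1cc(O)c2c(c1)O[C@H](c1cc(O)c(O)c(O)c1)[C@@H](O)C2 | starting material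
4 | 6,8-dibromo-(+)-gallocatechin, (2R,3S)-6,8-dibromo-2-(3,4,5-trihydroxyphenyl)chromane-3,5,7-triol | Oc1c(Br)c(O)c2c(c1Br)O[C@H](c1cc(O)c(O)c(O)c1)[C@@H](O)C2 | intermediate
5 | para-quinone methide, 4-[(2S)-3-(3,5-dibromo-2,4,6-trihydroxyphenyl)-2-hydroxypropylidene]-2,6-dihydroxycyclohexa-2,5-dien-1-one | O=C1C(O)=CC(=C[C@@H](O)Cc2c(O)c(Br)c(O)c(Br)c2O)C=C1O | intermediate
6 | (2S,3R)-5,7-bis(benzyloxy)-8-[(1R,2S)-3-(3,5-dibromo-2,4,6-trihydroxyphenyl)-2-hydroxy-1-(3,4,5-trihydroxyphenyl)propyl]-2-[3,4,5-tris(benzyloxy)phenyl]chroman-3-ol | O[C@@H](Cc1c(O)c(Br)c(O)c(Br)c1O)[C@H](c1cc(O)c(O)c(O)c1)c1c(OCc2ccccc2)cc(OCc2ccccc2)c2c1O[C@@H](c1cc(OCc3ccccc3)c(OCc3ccccc3)c(OCc3ccccc3)c1)[C@H](O)C2 | intermediate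
7 | (2S,3R)-5,7-bis(benzyloxy)-8-{(1R,2S)-3-[2,4,6-tris(benzyloxy)-3,5-dibromophenyl]-2-hydroxy-1-[3,4,5-tris(benzyloxy)phenyl]propyl}-2-[3,4,5-tris(benzyloxy)phenyl]chroman-3-ol | O[C@@H](Cc1c(OCc2ccccc2)c(Br)c(OCc2ccccc2)c(Br)c1OCc1ccccc1)[C@H](c1cc(OCc2ccccc2)c(OCc2ccccc2)c(OCc2ccccc2)c1)c1c(OCc2ccccc2)cc(OCc2ccccc2)c2c1O[C@@H](c1cc(OCc3ccccc3)c(OCc3ccccc3)c(OCc3ccccc3)c1)[C@H](O)C2 | intermediate
8 | 3,4,5-tris(benzyloxy)benzoic acid | OC(=O)c1cc(OCc2ccccc2)c(OCc2ccccc2)c(OCc2ccccc2)c1 | starting material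
9 | (2S,3R)-5,7-bis(benzyloxy)-8-{(1R,2S)-3-[2,4,6-tris(benzyloxy)-3,5-dibromophenyl]-2-[3,4,5-tris(benzyloxy)benzoyloxy]-1-[3,4,5-tris(benzyloxy)phenyl]propyl}-2-[3,4,5-tris(benzyloxy)phenyl]chroman-3-yl 3,4,5-tris(benzyloxy)benzoate | O=C(O[C@@H](Cc1c(OCc2ccccc2)c(Br)c(OCc2ccccc2)c(Br)c1OCc1ccccc1)[C@H](c1cc(OCc2ccccc2)c(OCc2ccccc2)c(OCc2ccccc2)c1)c1c(OCc2ccccc2)cc(OCc2ccccc2)c2c1O[C@@H](c1cc(OCc3ccccc3)c(OCc3ccccc3)c(OCc3ccccc3)c1)[C@H](OC(=O)c1cc(OCc3ccccc3)c(OCc3ccccc3)c(OCc3ccccc3)c1)C2)c1cc(OCc2ccccc2)c(OCc2ccccc2)c(OCc2ccccc2)c1 | intermediate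
10 | (2S,3R)-5,7-dihydroxy-8-[(1R,2S)-2-(3,4,5-trihydroxybenzoyloxy)-1-(3,4,5-trihydroxyphenyl)-3-(2,4,6-trihydroxyphenyl)propyl]-2-(3,4,5-trihydroxyphenyl)chroman-3-yl 3,4,5-trihydroxybenzoate | O=C(O[C@@H](Cc1c(O)cc(O)cc1O)[C@H](c1cc(O)c(O)c(O)c1)c1c(O)cc(O)c2c1O[C@@H](c1cc(O)c(O)c(O)c1)[C@H](OC(=O)c1cc(O)c(O)c(O)c1)C2)c1cc(O)c(O)c(O)c1 | target

**Summary**

Total step count: 6. Longest linear sequence: 5 steps (steps 2, 3, 4, 5, 6 from 3; equally steps 1, 3, 4, 5, 6 from 1).

**Steps most likely to fail**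

Step 3. Ring opening of 4 may be too slow under the weakly acidic conditions that the nucleophile tolerates. The quinone methide could then be lost by a 1,2-hydride shift to the 1,3-diarylpropan-2-one, 2 could begin to ionise at its own C2, or facial selectivity at the diarylmethine carbon could be poor. The fallback separates ring opening from C–C bond formation. From 4, base-mediated ring opening in the presence of benzyl mercaptan (BnSH, aqueous NaOH, pH about 12, 40 °C, argon), the known thiol capture of the flavan-3-ol quinone methide, should give (2S)-1-(benzylsulfanyl)-3-(3,5-dibromo-2,4,6-trihydroxyphenyl)-1-(3,4,5-trihydroxyphenyl)propan-2-ol F1 as a mixture of epimers at the sulfur-bearing carbon. Benzylation of its six phenols (BnBr, K2CO3, DMF) should give (2S)-1-(benzylsulfanyl)-3-[2,4,6-tris(benzyloxy)-3,5-dibromophenyl]-1-[3,4,5-tris(benzyloxy)phenyl]propan-2-ol F2. Activation of this thioether with AgBF4 (THF–CH2Cl2, −40 °C) in the presence of 2, the thiophilic benzylic thioether coupling used for interflavan bonds, should then give 7 directly, so the route is rejoined at 7 and step 4 is skipped. The low temperature should also let the 1,3-allylic strain model express itself more fully.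

Step 2. The brominating agent may oxidise the free pyrogallol ring B, or bromination may go beyond two bromines. The fallback masks ring B first. From 3, dichlorodiphenylmethane (Ph2CCl2, diphenyl ether, 170 °C) should give the ketal (2R,3S)-2-(7-hydroxy-2,2-diphenyl-1,3-benzodioxol-5-yl)chromane-3,5,7-triol F3. NBS (2 equiv, THF, −40 °C) should brominate C6 and C8 to give (2R,3S)-6,8-dibromo-2-(7-hydroxy-2,2-diphenyl-1,3-benzodioxol-5-yl)chromane-3,5,7-triol F4. Hydrolysis of the ketal (AcOH–H2O 4:1, 80 °C) should return 4. Any C2 epimerisation during the hydrolysis is harmless, because both epimers open to the same 5.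

Step 6. Bromide released from the two aryl bromides may poison the catalyst and stall the seventeen-fold debenzylation, or the basic scavenger may promote air oxidation of the four pyrogallol rings on work-up. The fallback removes the bromines by radical reduction before hydrogenation. From 9, Bu3SnH and AIBN (toluene, 90 °C) should reduce both C–Br bonds to give the bromine-free perbenzylated bis-gallate (2S,3R)-5,7-bis(benzyloxy)-8-{(1R,2S)-3-[2,4,6-tris(benzyloxy)phenyl]-2-[3,4,5-tris(benzyloxy)benzoyloxy]-1-[3,4,5-tris(benzyloxy)phenyl]propyl}-2-[3,4,5-tris(benzyloxy)phenyl]chroman-3-yl 3,4,5-tris(benzyloxy)benzoate F5. Hydrogenolysis of this compound without base (H2, Pd(OH)2 on carbon, THF–MeOH) should give 10.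

**Further compounds**

F1 | step 3 | (2S)-1-(benzylsulfanyl)-3-(3,5-dibromo-2,4,6-trihydroxyphenyl)-1-(3,4,5-trihydroxyphenyl)propan-2-ol (epimers at C1) | O[C@@H](Cc1c(O)c(Br)c(O)c(Br)c1O)C(SCc1ccccc1)c1cc(O)c(O)c(O)c1
F2 | step 3 | (2S)-1-(benzylsulfanyl)-3-[2,4,6-tris(benzyloxy)-3,5-dibromophenyl]-1-[3,4,5-tris(benzyloxy)phenyl]propan-2-ol (epimers at C1) | O[C@@H](Cc1c(OCc2ccccc2)c(Br)c(OCc2ccccc2)c(Br)c1OCc1ccccc1)C(SCc1ccccc1)c1cc(OCc2ccccc2)c(OCc2ccccc2)c(OCc2ccccc2)c1
F3 | step 2 | (2R,3S)-2-(7-hydroxy-2,2-diphenyl-1,3-benzodioxol-5-yl)chromane-3,5,7-triol | Oc1cc(O)c2c(c1)O[C@H](c1cc(O)c3OC(c4ccccc4)(c4ccccc4)Oc3c1)[C@@H](O)C2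
F4 | step 2 | (2R,3S)-6,8-dibromo-2-(7-hydroxy-2,2-diphenyl-1,3-benzodioxol-5-yl)chromane-3,5,7-triol | Oc1c(Br)c(O)c2c(c1Br)O[C@H](c1cc(O)c3OC(c4ccccc4)(c4ccccc4)Oc3c1)[C@@H](O)C2
F5 | step 6 | (2S,3R)-5,7-bis(benzyloxy)-8-{(1R,2S)-3-[2,4,6-tris(benzyloxy)phenyl]-2-[3,4,5-tris(benzyloxy)benzoyloxy]-1-[3,4,5-tris(benzyloxy)phenyl]propyl}-2-[3,4,5-tris(benzyloxy)phenyl]chroman-3-yl 3,4,5-tris(benzyloxy)benzoate | O=C(O[C@@H](Cc1c(OCc2ccccc2)cc(OCc2ccccc2)cc1OCc1ccccc1)[C@H](c1cc(OCc2ccccc2)c(OCc2ccccc2)c(OCc2ccccc2)c1)c1c(OCc2ccccc2)cc(OCc2ccccc2)c2c1O[C@@H](c1cc(OCc3ccccc3)c(OCc3ccccc3)c(OCc3ccccc3)c1)[C@H](OC(=O)c1cc(OCc3ccccc3)c(OCc3ccccc3)c(OCc3ccccc3)c1)C2)c1cc(OCc2ccccc2)c(OCc2ccccc2)c(OCc2ccccc2)c1
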